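The flask is a closed, stirred vessel charged like the winter and spring runs, except that it holds 1.20 M of solid reagent. Substrate is the smallest charge.

| flask | substrate | second reagent | third reagent | solid reagent | remark | time |
|---|---|---|---|---|---|---|
| winter | 0.48 M | 0.528 M | 1.44 M | 0.60 M | run made earlier |  |
| spring | 0.48 M | 0.528 M | 1.44 M | 0.90 M | run made earlier |  |
| flask | 0.48 M | 0.528 M | 1.44 M | 1.20 M |  | 10 d |

- winter (time / d: target / %, idle adduct / %): 2.08: 27.5, 0; 4.00: 53.7, 0; 6.00: 69.7, 0; 8.00: 80.0, 0
- spring (time / d: target / %, idle adduct / %): 0.625: 2.8, 0.6; 1.67: 20.0, 0; 3.00: 41.6, 0.1; 8.00: 79.3, 0

(readings scatter by 0.5 percentage points)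

- percent here means substrate units held: one idle adduct counts as two
- what is said of target includes idle adduct and crystals
- solid reagent, crystals is a solid; its amount is given per volume of the solution
- what was read earlier has a scatter of 0.5 percentage points, one standard deviation
- at the start none of the solid reagent is in solution
- in an amount of target, one idle adduct counts as one target
- partner is what solid reagent becomes in solution

- target and idle adduct and crystals together at 10 d, in percent of the substrate charged
- concentration of partner in solution at 10 d, in percent of saturation

I wrote the balance of substrate: whatever is not read as target is still owed. In the winter run that owed share shrank by a factor of 0.654 from 4.00 d to 6.00 d, then 0.660 up to 8.00 d. Carrying the last factor forward to 10 d left 13.2%.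

The spring run offered a second way, from other readings at another solid load. Between 3.00 d and 8.00 d its owed share shrank by 0.660 over a stretch as long as winter's last, which left 13.7%. The two ways part by 0.50 percentage points, and one reading scatters by 0.5 points, so I trusted both and took their mean, an estimate carried over from lower solid loads, as the gap, the share of charged substrate not yet target in the flask at the asked time: 13.4%. I reckoned nothing for saturation.

The forecast gave 86.5% and 99%, holding that “Solid load therefore doesn't matter while solid remains”.

The flask gave 85.9% and 100%.

    substrate + partner → intermediate A (k = 0.650 /M/h)
    second reagent + intermediate A → intermediate B (k = 0.0598 /M/h)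
    solid reagent ⇌ partner, rate k3*(cs3 - [partner]) while solid is left; crystals form when [partner] > cs3 (solubility = 0.430 M, k = 0.551 /h)
    third reagent + intermediate B → target (k = 0.0170 /M/h)
    crystals ⇌ target, rate k5*(cs5 - [target]) while solid is left; crystals form when [target] > cs5 (solubility = 0.460 M, k = 0.866 /h)
    substrate + target ⇌ idle adduct, settled at all times (K = 1.10 /M)

With substrate, the limiting reagent, at 0% in the flask at 10 d, its gap of 14.1% against my 13.4% stood as intermediate A at 8.68% and intermediate B at 5.43%. With second reagent down at 0.471 M, all else held, the answer had moved by 5 points from this flask's. The neighbouring flask, with 0.32 M of second reagent, or 0.667 equiv, reached 61.0%. Its gap was 39.0%, 2.91 times the one I reckoned for the flask, and its charge of second reagent fell short of the substrate by 33.3% of the substrate charged. Intermediate A held 35.9% of the substrate charged there, with 3.8% of the charged second reagent remaining.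

Readings and results are calculated on assumed constants; noise was put on by code.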